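**Retrosynthetic overview**
- Target 17 ← MOM removal ← C8 prenylation (phenoxide C-alkylation) of chromene diol 14.
- Pyran ring (O1, C2, C3, C4, C4a, C8a) ← propargyl Claisen rearrangement and oxa-6π closure of the O4-(1,1-dimethylpropargyl) ether of acylphloroglucinol 7; the two ortho hydroxyls are acetylated so that only O4 can close the ring.
- The strategy rests on ring A (C4a, C5, C6, C7, C8, C8a; oxygen on C5, C7 and C8a, aroyl on C6): it is an acylphloroglucinol, a folded aroyl triketide, and so comes from 6-aroylmethyl-4-hydroxy-2-pyrone 5 by exchange of the ring oxygen for carbon (one new C–C bond).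
- Pyrone 5 ← acylation of the dianion of 4-hydroxy-6-methyl-2-pyrone 3 with MOM-protected methyl 3-hydroxybenzoate 2.
- Ring order: ring A (step 3), then the pyran ring (step 6); the 3-hydroxyphenyl ring is bought.

Key step: step 3

Remark: the target has no stereocentre and no stereogenic double bond; it is achiral, so the route needs no stereocontrol.

**Step 1**
Reactants: 1 methyl 3-hydroxybenzoate
Product: 2 methyl 3-(methoxymethoxy)benzoate
Conditions: MOMCl, K2CO3, acetone, 0 °C→rt
Reagents that add atoms: chloromethyl methyl ether (MOMCl), COCCl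
Why: Williamson-type O-alkylation of the phenoxide by the reactive α-chloro ether (MOM protection); the methyl ester is untouched by carbonate in acetone.

**Step 2**
Reactants: 3 4-hydroxy-6-methyl-2H-pyran-2-one; 2 methyl 3-(methoxymethoxy)benzoate
Product: 5 4-hydroxy-6-{2-[3-(methoxymethoxy)phenyl]-2-oxoethyl}-2H-pyran-2-one, via dilithio dianion 4 (not isolated)
Conditions: LDA (3.2 equiv), THF, −78 °C; then 2, −78→0 °C; AcOH quench
Reagents that add atoms: none
Why: After the 4-OH, the 6-methyl group (vinylogous α-position of the lactone) is deprotonated, and dianion 4 should react at this more basic carbon with the non-enolisable aryl ester in a crossed Claisen acylation, the third equivalent of base taking up the acidic proton of 5 so that the acylation runs to completion.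

**Step 3**
Reactants: 5 4-hydroxy-6-{2-[3-(methoxymethoxy)phenyl]-2-oxoethyl}-2H-pyran-2-one
Product: 7 [3-(methoxymethoxy)phenyl](2,4,6-trihydroxyphenyl)methanone, via triketo ester 6 (not isolated)
Conditions: Mg(OMe)2 (8 equiv), MeOH, reflux, Ar; then cold 1 M HCl to pH 4–5
Reagents that add atoms: none
Why: Magnesium methoxide opens the lactone of 5 at C2 to the magnesium-chelated triketo ester 6, whose methylene between the aryl ketone and the neighbouring ketone (heptanoate C6, the future chromene C6) adds as its enolate to the ester carbonyl (heptanoate C1, the future C5/C7, equivalent at this symmetric stage), and loss of methoxide with threefold enolisation aromatises the trione to 7. The closest known reaction type is the biomimetic polyketide Claisen (Dieckmann-type) cyclisation by which magnesium methoxide turns 6-(2-oxoalkyl)-4-hydroxy-2-pyrones and 3,5,7-triketo esters into acylphloroglucinols. Ring A is closed by a favoured 6-exo-trig enolate closure (enolexo when drawn through the aryl-ketone enolate), which forms one C–C bond and puts the side-chain carbon in the place of the pyrone ring oxygen. No stereocentre is formed. The selectivity needed is Claisen against aldol folding (attack of heptanoate C2 on the aryl ketone would give a resorcylate ester): in the magnesium chelate the three ketones are held as enolates and are poor acceptors, the ester is the one carbonyl that stays un-enolised and is activated by the metal, and the Claisen path is made irreversible by methoxide loss and aromatisation, whereas an aldol adduct can revert in the dry medium. The MOM ether is inert to the base.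

**Step 4**
Reactants: 7 [3-(methoxymethoxy)phenyl](2,4,6-trihydroxyphenyl)methanone; 8 3-chloro-3-methylbut-1-yne
Product: 9 {2,6-dihydroxy-4-[(2-methylbut-3-yn-2-yl)oxy]phenyl}[3-(methoxymethoxy)phenyl]methanone
Conditions: K2CO3 (1.2 equiv), KI (cat.), CuI (cat.), acetone, 55 °C
Reagents that add atoms: none
Why: The 4-hydroxyl (para to the carbonyl) is the most acidic and the only one outside the O–H···O=C chelate, so the mild base should ionise it first, and the copper-activated tertiary propargylic chloride alkylates this phenoxide on oxygen (copper-assisted Williamson-type propargylation).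

**Step 5**
Reactants: 9 {2,6-dihydroxy-4-[(2-methylbut-3-yn-2-yl)oxy]phenyl}[3-(methoxymethoxy)phenyl]methanone
Product: 10 2-[3-(methoxymethoxy)benzoyl]-5-[(2-methylbut-3-yn-2-yl)oxy]-1,3-phenylene diacetate
Conditions: Ac2O, pyridine, DMAP (cat.), CH2Cl2, rt
Reagents that add atoms: acetic anhydride, CC(=O)OC(C)=O
Why: DMAP-catalysed acetylation of the two remaining chelated phenols blocks both ortho oxygens, so that in step 6 only O4 can become the pyran oxygen.

**Step 6**
Reactants: 10 2-[3-(methoxymethoxy)benzoyl]-5-[(2-methylbut-3-yn-2-yl)oxy]-1,3-phenylene diacetate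
Product: 13 6-[3-(methoxymethoxy)benzoyl]-2,2-dimethyl-2H-chromene-5,7-diyl diacetate, via allenylphenol 11 (not isolated), via ortho-quinone methide 12 (not isolated)
Conditions: o-xylene, reflux (ca. 144 °C), Ar
Reagents that add atoms: none
Why: Aromatic propargyl Claisen rearrangement to either of the two equivalent ortho carbons gives allenylphenol 11, a [1,5]-H shift from the freed O4–H gives the Z-configured ortho-quinone methide 12, and oxa-6π electrocyclisation closes the 2,2-dimethyl-2H-chromene; the oxygen on the other flank is acetylated, so the ring can close only on O4.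

**Step 7**
Reactants: 13 6-[3-(methoxymethoxy)benzoyl]-2,2-dimethyl-2H-chromene-5,7-diyl diacetate
Product: 14 (5,7-dihydroxy-2,2-dimethyl-2H-chromen-6-yl)[3-(methoxymethoxy)phenyl]methanone
Conditions: K2CO3 (0.2 equiv), MeOH, 0 °C→rt; then pH 5 buffer
Reagents that add atoms: none
Why: Base-catalysed transesterification (methanolysis) of the two aryl acetates; the MOM ether, the diaryl ketone and the chromene are inert to these conditions.

**Step 8**
Reactants: 14 (5,7-dihydroxy-2,2-dimethyl-2H-chromen-6-yl)[3-(methoxymethoxy)phenyl]methanone; 15 1-bromo-3-methylbut-2-ene (prenyl bromide)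
Product: 16 [5,7-dihydroxy-2,2-dimethyl-8-(3-methylbut-2-en-1-yl)-2H-chromen-6-yl][3-(methoxymethoxy)phenyl]methanone
Conditions: 10% aq. KOH, 15 (1.1 equiv), 0 °C→rt; then AcOH to pH 5
Reagents that add atoms: none
Why: In water the phenoxide oxygens are solvated, so the ambident acylphloroglucinol anion should be alkylated at carbon (SN2 phenoxide C-alkylation with rearomatisation), and C8 is the only unsubstituted ring carbon, ortho to O7 and para to O5.

**Step 9**
Reactants: 16 [5,7-dihydroxy-2,2-dimethyl-8-(3-methylbut-2-en-1-yl)-2H-chromen-6-yl][3-(methoxymethoxy)phenyl]methanone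
Product: 17 [5,7-dihydroxy-2,2-dimethyl-8-(3-methylbut-2-en-1-yl)-2H-chromen-6-yl](3-hydroxyphenyl)methanone
Conditions: HCl (ca. 1 M in MeOH), rt
Reagents that add atoms: none
Why: Acid-catalysed acetal exchange with methanol cleaves the MOM ether at room temperature, conditions mild enough to leave the ortho-prenylphenol and the chromene uncyclised.

**Compound list**
1 | methyl 3-hydroxybenzoate | COC(=O)c1cccc(O)c1 | starting material
2 | methyl 3-(methoxymethoxy)benzoate | COCOc1cccc(c1)C(=O)OC | intermediate
3 | 4-hydroxy-6-methyl-2H-pyran-2-one | CC1=CC(O)=CC(=O)O1 | starting material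
4 | dilithio dianion of 3 (4-oxido, 6-methylene carbanion) | [Li+].[Li+].[CH2-]C1=CC([O-])=CC(=O)O1 | intermediate
5 | 4-hydroxy-6-{2-[3-(methoxymethoxy)phenyl]-2-oxoethyl}-2H-pyran-2-one | COCOc1cccc(c1)C(=O)CC1=CC(O)=CC(=O)O1 | intermediate
6 | methyl 7-[3-(methoxymethoxy)phenyl]-3,5,7-trioxoheptanoate (present as its magnesium chelate) | COCOc1cccc(c1)C(=O)CC(=O)CC(=O)CC(=O)OC | intermediate
7 | [3-(methoxymethoxy)phenyl](2,4,6-trihydroxyphenyl)methanone | COCOc1cccc(c1)C(=O)c1c(O)cc(O)cc1O | intermediate
8 | 3-chloro-3-methylbut-1-yne | CC(C)(Cl)C#C | starting material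
9 | {2,6-dihydroxy-4-[(2-methylbut-3-yn-2-yl)oxy]phenyl}[3-(methoxymethoxy)phenyl]methanone | COCOc1cccc(c1)C(=O)c1c(O)cc(OC(C)(C)C#C)cc1O | intermediate
10 | 2-[3-(methoxymethoxy)benzoyl]-5-[(2-methylbut-3-yn-2-yl)oxy]-1,3-phenylene diacetate | COCOc1cccc(c1)C(=O)c1c(OC(C)=O)cc(OC(C)(C)C#C)cc1OC(C)=O | intermediate
11 | 5-hydroxy-2-[3-(methoxymethoxy)benzoyl]-4-(3-methylbuta-1,2-dien-1-yl)-1,3-phenylene diacetate (allenylphenol) | COCOc1cccc(c1)C(=O)c1c(OC(C)=O)cc(O)c(C=C=C(C)C)c1OC(C)=O | intermediate
12 | 3-[3-(methoxymethoxy)benzoyl]-5-[(Z)-3-methylbut-2-en-1-ylidene]-6-oxocyclohexa-1,3-diene-2,4-diyl diacetate (ortho-quinone methide) | COCOc1cccc(c1)C(=O)C1=C(OC(C)=O)/C(=C/C=C(C)C)C(=O)C=C1OC(C)=O | intermediate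
13 | 6-[3-(methoxymethoxy)benzoyl]-2,2-dimethyl-2H-chromene-5,7-diyl diacetate | COCOc1cccc(c1)C(=O)c1c(OC(C)=O)cc2OC(C)(C)C=Cc2c1OC(C)=O | intermediate
14 | (5,7-dihydroxy-2,2-dimethyl-2H-chromen-6-yl)[3-(methoxymethoxy)phenyl]methanone | COCOc1cccc(c1)C(=O)c1c(O)cc2OC(C)(C)C=Cc2c1O | intermediate
15 | 1-bromo-3-methylbut-2-ene (prenyl bromide) | CC(C)=CCBr | starting material
16 | [5,7-dihydroxy-2,2-dimethyl-8-(3-methylbut-2-en-1-yl)-2H-chromen-6-yl][3-(methoxymethoxy)phenyl]methanone | COCOc1cccc(c1)C(=O)c1c(O)c(CC=C(C)C)c2OC(C)(C)C=Cc2c1O | intermediate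
17 | [5,7-dihydroxy-2,2-dimethyl-8-(3-methylbut-2-en-1-yl)-2H-chromen-6-yl](3-hydroxyphenyl)methanone | CC(C)=CCc1c(O)c(C(=O)c2cccc(O)c2)c(O)c2c1OC(C)(C)C=C2 | target

**Step count**
Total steps: 9. Longest linear sequence: 9 steps (1 → 17; pyrone 3 enters at step 2).

**Steps most likely to fail**

1. Step 3 (key step). The opened chain may fold by aldol addition of the ester-side methylene to the aryl ketone instead of by Claisen closure. It may also suffer retro-Claisen cleavage by methoxide, or relactonise on work-up. Fallback, setting out from 2 and coming back at 7: ester 2 would be converted with N,O-dimethylhydroxylamine hydrochloride and iPrMgCl (THF, −20 °C) into the Weinreb amide N-methoxy-N-methyl-3-(methoxymethoxy)benzamide F1. Commercial 1,3,5-tris(benzyloxy)benzene would be brominated with NBS to 1,3,5-tris(benzyloxy)-2-bromobenzene F2. Bromine–lithium exchange on F2 (n-BuLi, THF, −78 °C) and addition of the aryllithium to F1 should give the ketone [3-(methoxymethoxy)phenyl][2,4,6-tris(benzyloxy)phenyl]methanone F3. Hydrogenolysis of the three benzyl ethers (H2, Pd/C, EtOAc, rt), which leaves the MOM ether intact, would then give 7.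

2. Step 8. Alkylation may take place on oxygen instead of carbon, and a second, dearomatising alkylation at C8 may follow the first. Fallback, setting out from 14 and coming back at 16: electrophilic iodination of the single free ring position with NIS (MeCN, 0 °C) would give (5,7-dihydroxy-8-iodo-2,2-dimethyl-2H-chromen-6-yl)[3-(methoxymethoxy)phenyl]methanone F4. Stille coupling of F4 with tributyl(3-methylbut-2-en-1-yl)stannane (Pd(PPh3)4, DMF, 85 °C) should then deliver 16 with the prenyl group bound through its CH2 carbon.

3. Step 4. Etherification may not stay at O4 (a second ether at an ortho oxygen, or C-propargylation at C3), and the tertiary chloride may react slowly with the delocalised phenoxide. Fallback, setting out from 7 and coming back at 10: peracetylation (Ac2O, pyridine, DMAP) would give 2-[3-(methoxymethoxy)benzoyl]benzene-1,3,5-triyl triacetate F5. Selective thiolysis of the unhindered acetate para to the ketone (PhSH, imidazole, NMP, 0 °C) would give 5-hydroxy-2-[3-(methoxymethoxy)benzoyl]-1,3-phenylene diacetate F6, in which O4 is the only free hydroxyl. Copper-catalysed etherification of F6 with 8 (DBU, CuCl2·2H2O cat., MeCN, 0 °C) should then give 10 directly.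

**Further compounds**
F1 | step 3 | N-methoxy-N-methyl-3-(methoxymethoxy)benzamide | COCOc1cccc(c1)C(=O)N(C)OC
F2 | step 3 | 1,3,5-tris(benzyloxy)-2-bromobenzene | Brc1c(OCc2ccccc2)cc(OCc2ccccc2)cc1OCc1ccccc1
F3 | step 3 | [3-(methoxymethoxy)phenyl][2,4,6-tris(benzyloxy)phenyl]methanone | COCOc1cccc(c1)C(=O)c1c(OCc2ccccc2)cc(OCc2ccccc2)cc1OCc1ccccc1
F4 | step 8 | (5,7-dihydroxy-8-iodo-2,2-dimethyl-2H-chromen-6-yl)[3-(methoxymethoxy)phenyl]methanone | COCOc1cccc(c1)C(=O)c1c(O)c(I)c2OC(C)(C)C=Cc2c1O
F5 | step 4 | 2-[3-(methoxymethoxy)benzoyl]benzene-1,3,5-triyl triacetate | COCOc1cccc(c1)C(=O)c1c(OC(C)=O)cc(OC(C)=O)cc1OC(C)=O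
F6 | step 4 | 5-hydroxy-2-[3-(methoxymethoxy)benzoyl]-1,3-phenylene diacetate | COCOc1cccc(c1)C(=O)c1c(OC(C)=O)cc(O)cc1OC(C)=O
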